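**Retrosynthetic overview**
1. Target 23 ⇐ pentasilyl ether 22 (fluoride) ⇐ exo Diels–Alder of 2'-hydroxychalcone 8 with dehydroprenyl diene 21 on a VANOL–boron template; this forms the cyclohexene (second and last ring made) and sets C1, C5 and C6.
2. Diene 21 ⇐ iodo-dihydroflavonol 18 + dienyl boronate 20 (Pd(dppf)Cl2 Suzuki coupling).
3. Key disconnection: the C3–C4 bond of the pyranone of 18 ⇐ dialdehyde 17. The ring A aldehyde carbon reacts as an acyl anion (Breslow intermediate of a chiral triazolylidene) with the α-aryloxy aldehyde carbon, with dynamic kinetic resolution; this is the first ring made and sets C2 and C3 together.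
4. 17 ⇐ ozonolysis of branched allyl aryl ether 15 ⇐ carbonate 13 (aldehyde 10 + CH2=CHMgBr) + phenol 14 with [Ir(cod)Cl]2/P(OPh)3.
5. 8 ⇐ LiN(SiMe3)2 Claisen–Schmidt condensation of C-prenylated acetophenone 4 with aldehyde 6.

Assumption: the sense of induction of the triazolium salt (step 10) is assigned by analogy with related substrates and has not been verified for these compounds, while that of VANOL (step 13) is to be established on the first run; both are sold in either mirror-image form.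

TBS = tert-butyldimethylsilyl; TIPS = triisopropylsilyl.

**Step 1**
Reactants: 1 2,4-dihydroxyacetophenone; 2 prenyl bromide
Product: 3 1-[2,4-dihydroxy-3-(3-methylbut-2-en-1-yl)phenyl]ethanone
Conditions: 10% aq. KOH, 0 °C → rt; chromatography
Reagents that add atoms: none
Why: Phenolate C-alkylation in water (O-alkylation is suppressed by hydrogen bonding) goes mainly to C3, the carbon activated by both oxygens; the yield is modest and the 5-prenyl isomer is separated.

**Step 2**
Reactants: 3 1-[2,4-dihydroxy-3-(3-methylbut-2-en-1-yl)phenyl]ethanone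
Product: 4 1-[4-(TBS-oxy)-2-hydroxy-3-(3-methylbut-2-en-1-yl)phenyl]ethanone
Conditions: TBSCl (1.05 equiv), imidazole, CH2Cl2, 0 °C
Reagents that add atoms: tert-butyldimethylsilyl chloride, CC(C)(C)[Si](C)(C)Cl
Why: Selective silylation; the 2-OH is hydrogen-bonded to the acetyl group, so one equivalent of silyl chloride takes only the 4-OH.

**Step 3**
Reactants: 5 2,4-dihydroxybenzaldehyde
Product: 6 2,4-bis(TIPS-oxy)benzaldehyde
Conditions: TIPSOTf (2.4 equiv), 2,6-lutidine, CH2Cl2, 0 °C → rt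
Reagents that add atoms: triisopropylsilyl trifluoromethanesulfonate, CC(C)[Si](OS(=O)(=O)C(F)(F)F)(C(C)C)C(C)C
Why: The silyl triflate silylates both phenols, including the chelated one; TIPS is chosen because it does not migrate to the neighbouring alkoxide formed in step 4.

**Step 4**
Reactants: 4 1-[4-(TBS-oxy)-2-hydroxy-3-(3-methylbut-2-en-1-yl)phenyl]ethanone; 6 2,4-bis(TIPS-oxy)benzaldehyde
Product: 8 (E)-3-[2,4-bis(TIPS-oxy)phenyl]-1-[4-(TBS-oxy)-2-hydroxy-3-(3-methylbut-2-en-1-yl)phenyl]prop-2-en-1-one, via dilithium aldolate 7 (not isolated)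
Conditions: LiN(SiMe3)2 (2.3 equiv), THF, −78 °C; then 6, −78 °C → rt; aq. NH4Cl
Reagents that add atoms: none
Why: Claisen–Schmidt aldol condensation; the phenoxide–enolate dianion of 4 adds to 6 and the aldolate loses LiOH (E1cB) on warming to give the (E)-enone, and aryl silyl ethers survive this non-nucleophilic base.

**Step 5**
Reactants: 9 2-hydroxy-5-iodobenzaldehyde
Product: 10 2-(TBS-oxy)-5-iodobenzaldehyde
Conditions: TBSCl (1.2 equiv), imidazole, DMF, rt
Reagents that add atoms: tert-butyldimethylsilyl chloride, CC(C)(C)[Si](C)(C)Cl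
Why: Standard phenol silylation; the aldehyde and aryl iodide are inert.

**Step 6**
Reactants: 10 2-(TBS-oxy)-5-iodobenzaldehyde; 11 vinylmagnesium bromide
Product: 13 racemic 1-[2-(TBS-oxy)-5-iodophenyl]prop-2-en-1-yl methyl carbonate, via bromomagnesium alkoxide 12 (not isolated)
Conditions: CH2=CHMgBr (1.1 equiv), THF, −78 °C; then ClCO2Me (1.5 equiv), −78 → 0 °C
Reagents that add atoms: methyl chloroformate, COC(=O)Cl
Why: Grignard 1,2-addition followed by acylation of the magnesium alkoxide in the cold, which outpaces silyl migration from the neighbouring phenol; the centre is left racemic because step 10 resets it.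

**Step 7**
Reactants: 5 2,4-dihydroxybenzaldehyde
Product: 14 2-hydroxy-4-(TIPS-oxy)benzaldehyde
Conditions: TIPSCl (1.05 equiv), imidazole, CH2Cl2, 0 °C → rt
Reagents that add atoms: triisopropylsilyl chloride, CC(C)[Si](Cl)(C(C)C)C(C)C
Why: Selective silylation of the non-chelated 4-OH; TIPS is used because this oxygen ends up para to a ketone and must survive the aqueous base of step 12.

**Step 8**
Reactants: 13 racemic 1-[2-(TBS-oxy)-5-iodophenyl]prop-2-en-1-yl methyl carbonate; 14 2-hydroxy-4-(TIPS-oxy)benzaldehyde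
Product: 15 racemic 2-{1-[2-(TBS-oxy)-5-iodophenyl]prop-2-en-1-yloxy}-4-(TIPS-oxy)benzaldehyde
Conditions: [Ir(cod)Cl]2 (2.5 mol%), P(OPh)3 (10 mol%), THF, 50 °C; stop at full conversion
Reagents that add atoms: none
Why: Branched-selective allylic etherification through a (π-allyl)iridium complex; the phenoxide attacks the aryl-substituted terminus, and the methoxide released on decarboxylation is the only base.

**Step 9**
Reactants: 15 racemic 2-{1-[2-(TBS-oxy)-5-iodophenyl]prop-2-en-1-yloxy}-4-(TIPS-oxy)benzaldehyde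
Product: 17 racemic 2-{1-[2-(TBS-oxy)-5-iodophenyl]-2-oxoethoxy}-4-(TIPS-oxy)benzaldehyde, via secondary ozonide 16 (not isolated)
Conditions: O3, CH2Cl2, −78 °C (Sudan red endpoint); then Me2S, −78 °C → rt; used crude at once
Reagents that add atoms: ozone, [O-][O+]=O
Why: Ozonolysis with reductive work-up cleaves the only alkene to the aldehyde; the α-centre is labile, which step 10 exploits.

**Step 10 (key step)**
Reactants: 17 racemic 2-{1-[2-(TBS-oxy)-5-iodophenyl]-2-oxoethoxy}-4-(TIPS-oxy)benzaldehyde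
Product: 18 (2R,3R)-2-[2-(TBS-oxy)-5-iodophenyl]-3-hydroxy-7-(TIPS-oxy)chroman-4-one
Conditions: (5aR,10bS)-2-(pentafluorophenyl)-5a,10b-dihydro-4H,6H-indeno[2,1-b][1,2,4]triazolo[4,3-d][1,4]oxazin-2-ium tetrafluoroborate (10 mol%), i-Pr2NEt (1.0 equiv), toluene, 4 Å MS, argon, 0 °C → rt; quench with AcOH
Reagents that add atoms: none
Why: Proposed new method: the triazolylidene adds to the less hindered aryl aldehyde to give a Breslow acyl-anion equivalent that closes the six-membered ring onto the neighbouring aldehyde through a hydrogen-bonded chair-like transition state (aryl pseudo-equatorial, hence 2,3-trans, also the thermodynamic ketol), while the very acidic α-aryl-α-aryloxy aldehyde centre racemises through its enol under the amine base, so the chiral catalyst converts both enantiomers of 17 into (2R,3R)-18 (dynamic kinetic resolution); the closest known reaction type is the chiral triazolium-catalysed intramolecular crossed benzoin of salicylaldehyde-derived aldehyde–ketones to 3-hydroxychroman-4-ones.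

**Step 11**
Reactants: 19 2-methylbut-1-en-3-yne
Product: 20 (E)-4,4,5,5-tetramethyl-2-(3-methylbuta-1,3-dien-1-yl)-1,3,2-dioxaborolane
Conditions: pinacolborane (1.05 equiv), Cp2Zr(H)Cl (5 mol%), Et3N (10 mol%), neat, rt → 40 °C
Reagents that add atoms: pinacolborane, CC1(C)OBOC1(C)C
Why: Cp2Zr(H)Cl-catalysed syn, anti-Markovnikov hydroboration of the terminal alkyne gives the (E)-dienyl boronate and leaves the 1,1-disubstituted alkene alone.

**Step 12**
Reactants: 18 (2R,3R)-2-[2-(TBS-oxy)-5-iodophenyl]-3-hydroxy-7-(TIPS-oxy)chroman-4-one; 20 (E)-dienyl pinacol boronate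
Product: 21 (2R,3R)-2-{2-(TBS-oxy)-5-[(E)-3-methylbuta-1,3-dien-1-yl]phenyl}-3-hydroxy-7-(TIPS-oxy)chroman-4-one
Conditions: Pd(dppf)Cl2 (5 mol%), K3PO4 (2 equiv), degassed THF/H2O (10:1), rt
Reagents that add atoms: none
Why: Suzuki–Miyaura coupling of the aryl iodide at room temperature with retention of alkene geometry; the mild base, short time and absence of oxygen keep the ketol centres and silyl ethers intact.

**Step 13**
Reactants: 8 (E)-3-[2,4-bis(TIPS-oxy)phenyl]-1-[4-(TBS-oxy)-2-hydroxy-3-(3-methylbut-2-en-1-yl)phenyl]prop-2-en-1-one; 21 (2R,3R)-2-{2-(TBS-oxy)-5-[(E)-3-methylbuta-1,3-dien-1-yl]phenyl}-3-hydroxy-7-(TIPS-oxy)chroman-4-one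
Product: 22 (2R,3R)-2-{2-(TBS-oxy)-5-[(1R,5S,6R)-5-[2,4-bis(TIPS-oxy)phenyl]-6-[4-(TBS-oxy)-2-hydroxy-3-(3-methylbut-2-en-1-yl)benzoyl]-3-methylcyclohex-2-en-1-yl]phenyl}-3-hydroxy-7-(TIPS-oxy)chroman-4-one
Conditions: VANOL (1.5 equiv) of the handedness required to give 22, BH3·THF (1.5 equiv), AcOH (1.5 equiv), THF, rt, then evaporate; 8 (1.2 equiv) and 21, PhCF3, 4 Å MS, rt, 48 h; aq. NaHCO3; chromatography
Reagents that add atoms: none
Why: Diels–Alder cycloaddition in which the 2'-hydroxy-enone is chelated to the VANOL-bound boron, which activates the enone, shields one face and gives the "ortho" exo adduct with both aryl groups trans to the aroyl group (1R,5S,6R); the minor endo isomer is separated and the (2R,3R) centres of 21 are untouched.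

**Step 14**
Reactants: 22 pentasilyl ether
Product: 23 (2R,3R)-2-{5-[(1R,5S,6R)-6-[2,4-dihydroxy-3-(3-methylbut-2-en-1-yl)benzoyl]-5-(2,4-dihydroxyphenyl)-3-methylcyclohex-2-en-1-yl]-2-hydroxyphenyl}-3,7-dihydroxychroman-4-one
Conditions: Bu4NF (6 equiv), AcOH (6 equiv), THF, 0 °C → rt
Reagents that add atoms: none
Why: Fluoride cleaves all five aryl silyl ethers; the acetic acid buffer prevents base-induced opening or epimerisation of the dihydroflavonol, and no acid strong enough to cyclise the prenyl phenol is present.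

**Compound list**
1 | 2,4-dihydroxyacetophenone | CC(=O)c1ccc(O)cc1O | starting material
2 | prenyl bromide | CC(C)=CCBr | starting material
3 | 1-[2,4-dihydroxy-3-(3-methylbut-2-en-1-yl)phenyl]ethanone | CC(=O)c1ccc(O)c(CC=C(C)C)c1O | intermediate
4 | 1-[4-(TBS-oxy)-2-hydroxy-3-(3-methylbut-2-en-1-yl)phenyl]ethanone | CC(=O)c1ccc(O[Si](C)(C)C(C)(C)C)c(CC=C(C)C)c1O | intermediate
5 | 2,4-dihydroxybenzaldehyde | O=Cc1ccc(O)cc1O | starting material
6 | 2,4-bis(TIPS-oxy)benzaldehyde | O=Cc1ccc(O[Si](C(C)C)(C(C)C)C(C)C)cc1O[Si](C(C)C)(C(C)C)C(C)C | intermediate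
7 | dilithium aldolate of 4 and 6 (racemic) | CC(C)=CCc1c(O[Si](C)(C)C(C)(C)C)ccc(C(=O)CC(O[Li])c2ccc(O[Si](C(C)C)(C(C)C)C(C)C)cc2O[Si](C(C)C)(C(C)C)C(C)C)c1O[Li] | intermediate (not isolated)
8 | (E)-3-[2,4-bis(TIPS-oxy)phenyl]-1-[4-(TBS-oxy)-2-hydroxy-3-(3-methylbut-2-en-1-yl)phenyl]prop-2-en-1-one | CC(C)=CCc1c(O[Si](C)(C)C(C)(C)C)ccc(C(=O)/C=C/c2ccc(O[Si](C(C)C)(C(C)C)C(C)C)cc2O[Si](C(C)C)(C(C)C)C(C)C)c1O | intermediate
9 | 2-hydroxy-5-iodobenzaldehyde | O=Cc1cc(I)ccc1O | starting material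
10 | 2-(TBS-oxy)-5-iodobenzaldehyde | O=Cc1cc(I)ccc1O[Si](C)(C)C(C)(C)C | intermediate
11 | vinylmagnesium bromide | C=C[Mg]Br | starting material
12 | bromomagnesium 1-[2-(TBS-oxy)-5-iodophenyl]prop-2-en-1-olate (racemic) | C=CC(O[Mg]Br)c1cc(I)ccc1O[Si](C)(C)C(C)(C)C | intermediate (not isolated)
13 | racemic 1-[2-(TBS-oxy)-5-iodophenyl]prop-2-en-1-yl methyl carbonate | C=CC(OC(=O)OC)c1cc(I)ccc1O[Si](C)(C)C(C)(C)C | intermediate
14 | 2-hydroxy-4-(TIPS-oxy)benzaldehyde | O=Cc1ccc(O[Si](C(C)C)(C(C)C)C(C)C)cc1O | intermediate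
15 | racemic 2-{1-[2-(TBS-oxy)-5-iodophenyl]prop-2-en-1-yloxy}-4-(TIPS-oxy)benzaldehyde | C=CC(Oc1cc(O[Si](C(C)C)(C(C)C)C(C)C)ccc1C=O)c1cc(I)ccc1O[Si](C)(C)C(C)(C)C | intermediate
16 | secondary ozonide (1,2,4-trioxolane) of 15 | O=Cc1ccc(O[Si](C(C)C)(C(C)C)C(C)C)cc1OC(C1OCOO1)c1cc(I)ccc1O[Si](C)(C)C(C)(C)C | intermediate (not isolated)
17 | racemic 2-{1-[2-(TBS-oxy)-5-iodophenyl]-2-oxoethoxy}-4-(TIPS-oxy)benzaldehyde | O=CC(Oc1cc(O[Si](C(C)C)(C(C)C)C(C)C)ccc1C=O)c1cc(I)ccc1O[Si](C)(C)C(C)(C)C | intermediate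
18 | (2R,3R)-2-[2-(TBS-oxy)-5-iodophenyl]-3-hydroxy-7-(TIPS-oxy)chroman-4-one | Ic1ccc(O[Si](C)(C)C(C)(C)C)c([C@H]2Oc3cc(O[Si](C(C)C)(C(C)C)C(C)C)ccc3C(=O)[C@@H]2O)c1 | intermediate
19 | 2-methylbut-1-en-3-yne | C=C(C)C#C | starting material
20 | (E)-4,4,5,5-tetramethyl-2-(3-methylbuta-1,3-dien-1-yl)-1,3,2-dioxaborolane | C=C(C)/C=C/B1OC(C)(C)C(C)(C)O1 | intermediate
21 | (2R,3R)-2-{2-(TBS-oxy)-5-[(E)-3-methylbuta-1,3-dien-1-yl]phenyl}-3-hydroxy-7-(TIPS-oxy)chroman-4-one | C=C(C)/C=C/c1ccc(O[Si](C)(C)C(C)(C)C)c([C@H]2Oc3cc(O[Si](C(C)C)(C(C)C)C(C)C)ccc3C(=O)[C@@H]2O)c1 | intermediate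
22 | pentasilyl ether of the target (all-trans cyclohexene 1R,5S,6R; flavanonol 2R,3R) | CC(C)=CCc1c(O[Si](C)(C)C(C)(C)C)ccc(C(=O)[C@@H]2[C@@H](c3ccc(O[Si](C(C)C)(C(C)C)C(C)C)cc3O[Si](C(C)C)(C(C)C)C(C)C)CC(C)=C[C@H]2c2ccc(O[Si](C)(C)C(C)(C)C)c([C@H]3Oc4cc(O[Si](C(C)C)(C(C)C)C(C)C)ccc4C(=O)[C@@H]3O)c2)c1O | intermediate
23 | CNP0268637.1 | CC(C)=CCc1c(O)ccc(C(=O)[C@@H]2[C@@H](c3ccc(O)cc3O)CC(C)=C[C@H]2c2ccc(O)c([C@H]3Oc4cc(O)ccc4C(=O)[C@@H]3O)c2)c1O | target

**Totals**
Total steps: 14. Longest linear sequence: 8 steps (9 → 10 → 13 → 15 → 17 → 18 → 21 → 22 → 23).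

**Three steps most likely to fail**

Step 10. The carbene may instead add to the α-aryloxy aldehyde and expel the ring A phenoxide (redox ester formation), or racemisation of 17 may be too slow for a clean dynamic resolution. The fallback sets out from 10 and 14 and returns at 18. Enantioselective addition of (CH2=CH)2Zn to 10 with a chiral amino-alcohol ligand gives (R)-1-[2-(TBS-oxy)-5-iodophenyl]prop-2-en-1-ol F2. Mitsunobu etherification with 14 (PPh3, DIAD, inversion) gives (S)-2-{1-[2-(TBS-oxy)-5-iodophenyl]prop-2-en-1-yloxy}-4-(TIPS-oxy)benzaldehyde F3. Ozonolysis with Me2S work-up, through the ozonide F4 (not isolated), gives (R)-2-{1-[2-(TBS-oxy)-5-iodophenyl]-2-oxoethoxy}-4-(TIPS-oxy)benzaldehyde F5, kept free of base. SmI2 (THF, −78 °C) then joins the two aldehyde carbons through the ketyl radical anion of the aryl aldehyde, a reductive, non-basic reversed-polarity closure that leaves C2 untouched, to give (2R,3S,4S)-2-[2-(TBS-oxy)-5-iodophenyl]-7-(TIPS-oxy)chromane-3,4-diol F6. DDQ oxidises only the electron-rich benzylic C4 carbinol and gives 18; C3 is trans to the aryl group or is brought there by mild equilibration of the ketol.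

Step 13. The exo/endo ratio and facial control are unproven with this bulky silylated pair, and the free 3-OH of 21 may bind boron. The fallback sets out from 8 and 21 and returns at 22. The cycloaddition is run without any chiral promoter under electron-transfer catalysis by Ag nanoparticles on SiO2 (zerovalent silver; CH2Cl2, 50 °C). Because 21 is a single enantiomer, the two exo adducts are diastereomers and 22 is isolated by preparative HPLC; no new compound is made (F0).

Step 8. The ortho-silyloxy aryl group may slow the (π-allyl)iridium pathway, or the product may re-ionise and drift to the linear cinnamyl ether. The fallback sets out from 10 and 11 and returns at 15. Compound 11 is added to 10 and quenched with aq. NH4Cl to give racemic 1-[2-(TBS-oxy)-5-iodophenyl]prop-2-en-1-ol F1, which is joined to 14 by Mitsunobu etherification (PPh3, DIAD, toluene, 0 °C). This is a direct SN2 displacement at the carbinol carbon with no metal allyl intermediate.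

**Further compounds**
F1 | step 8 | racemic 1-[2-(TBS-oxy)-5-iodophenyl]prop-2-en-1-ol | C=CC(O)c1cc(I)ccc1O[Si](C)(C)C(C)(C)C
F2 | step 10 | (R)-1-[2-(TBS-oxy)-5-iodophenyl]prop-2-en-1-ol | C=C[C@@H](O)c1cc(I)ccc1O[Si](C)(C)C(C)(C)C
F3 | step 10 | (S)-2-{1-[2-(TBS-oxy)-5-iodophenyl]prop-2-en-1-yloxy}-4-(TIPS-oxy)benzaldehyde | C=C[C@H](Oc1cc(O[Si](C(C)C)(C(C)C)C(C)C)ccc1C=O)c1cc(I)ccc1O[Si](C)(C)C(C)(C)C
F4 | step 10 | secondary ozonide of F3 (not isolated) | O=Cc1ccc(O[Si](C(C)C)(C(C)C)C(C)C)cc1O[C@@H](C1OCOO1)c1cc(I)ccc1O[Si](C)(C)C(C)(C)C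
F5 | step 10 | (R)-2-{1-[2-(TBS-oxy)-5-iodophenyl]-2-oxoethoxy}-4-(TIPS-oxy)benzaldehyde | O=C[C@H](Oc1cc(O[Si](C(C)C)(C(C)C)C(C)C)ccc1C=O)c1cc(I)ccc1O[Si](C)(C)C(C)(C)C
F6 | step 10 | (2R,3S,4S)-2-[2-(TBS-oxy)-5-iodophenyl]-7-(TIPS-oxy)chromane-3,4-diol | Ic1ccc(O[Si](C)(C)C(C)(C)C)c([C@H]2Oc3cc(O[Si](C(C)C)(C(C)C)C(C)C)ccc3[C@H](O)[C@@H]2O)c1
F0 | step 13 | none | none
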